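## Structural features

The target 26 is a germacranolide: a ten-membered carbocycle C1–C10 fused through C6–C7 to a butenolide (O–C6, C7=C11, C12=O) whose α-carbon C11 carries the acetoxymethyl carbon C13. The ring bears an acetate at C1, a methyl at C10, a cis trisubstituted epoxide at C4–C5 (methyl on C4) and a tiglate at C8; the configuration read from the structure is 1S,4R,5S,6S,8S,10R. The stereocentres form a vicinal pair C10/C1 (methyl and acetoxy anti along the chain), a contiguous triad C4/C5/C6, and the lone C8, which faces C6 across the sp2 carbon C7. Fragile groups are the epoxide (acid, and a free C1 hydroxyl, which can open it at C4 to a tetrahydrofuran), the two allylic esters flanking the tetrasubstituted alkene (acyl shift), the tiglate (deconjugation) and the butenolide (base). The real difficulty is twofold: closing a ten-membered ring, and building the tetrasubstituted C7=C11 alkene with oxygenated carbons on all four positions (C6, C8, C12, C13) in the right geometry. The key step exploits the unit O–C8–C7=C11–C13–O, a cis-2-ene-1,4-diol, which is the reduced adduct of O2 with the diene C8=C7–C11=C13. That diene, with C7=C8 in the ring and C11=C13 outside it, is the exo-mode product of enyne metathesis between a C7≡C11 alkyne and a terminal C8 alkene; cis addition of oxygen then leaves C12 cis to C6 for the lactone.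

## Logic of the disconnections

26 ⇒ 23. The lactone C12–O6 bond is cut and C12 is returned to the alcohol level. This replaces the base-sensitive butenolide by a 1,4-diol on a Z-disposed alkene. The forward step needs an oxidant that takes the primary allylic hydroxyl of 23 before the secondary one and carries the lactol on to the lactone.

23 ⇒ 22 ⇒ 21 ⇒ 20. The two O–Si bonds are restored, then the ester C–O bonds at O8 (tigloyl) and O13 (acetyl) are cut. Four hydroxyls are thereby told apart: O6 and O12 stay masked from before ring closure, while O8 and O13 appear together and differ as secondary and primary. The forward steps demand a primary-selective acylation of 20 and a desilylation of 22 that spares the epoxide and does not move acyl groups.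

20 ⇒ 18. The C8–O and C13–O bonds are cut together (through 19) and one molecule of dioxygen is given back. One stereocentre and two oxygens disappear, leaving a conjugated diene. The forward step must be a [4+2] addition and not an ene reaction, and must take the face that gives 8S.

18 ⇒ 17. The ring bond C7=C8 and the exocyclic bond C11=C13 are cut; C8 is rejoined to C13 as a terminal alkene and C7 to C11 as a triple bond. The ring is gone, no stereocentre is touched, and all five remaining stereocentres sit on an open chain. The forward step must close a ten-membered ring in the exo mode against dimerisation.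

17 ⇒ 16 ⇒ 14. The C8=C13 double bond is cut to a C8 aldehyde, which is traced back to a terminal C8≡C9 alkyne. This is done because a terminal alkyne on C10 is what a propargylation delivers. The forward hydroboration must select the terminal alkyne over the internal one.

14 ⇒ 13 ⇒ 9 + 11 (11 from 10). The acetyl group is removed and the C1–C10 bond is cut between an aldehyde and a chiral allenylmetal. Two stereocentres come from one C–C bond formation under reagent control. The forward step needs anti selectivity and a C1 alkoxide that does not attack the epoxide before it is acetylated.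

9 ⇒ 7. The C1 aldehyde is returned to the trisubstituted alkene C1=C(CH3)2, the distal prenyl unit of the terpene chain. The forward cleavage must take this alkene and leave the alkyne.

7 ⇒ 6 ⇒ 3 + 4. The O6 silyl group is removed and the C6–C7 bond is cut into an epoxy aldehyde and the acetylide of 4. C7, C11 and C12 arrive in one piece and C6 is set by the neighbouring epoxide. The forward addition must follow the Felkin–Anh sense.

3 ⇒ 2 ⇒ 1. The oxidation level at C6 is lowered and the two epoxide C–O bonds are cut. The Z-allylic alcohol 1 supplies C1–C6 and C15, and its Z geometry encodes the cis epoxide. The forward step is an enantioselective epoxidation of the allylic alkene only.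

## Other disconnections considered

Alternative 1: The ring is made by expansion, not cyclisation: C8–C9 is formed while the C1–C6 bond of a cyclohexene is broken. The forward step is an anionic oxy-Cope rearrangement (KH, 18-crown-6) of a tertiary C6 alkoxide carrying a C7=C8 alkoxyvinyl group next to a C10=C9 isopropenyl group; protonation of the C6 enolate gives cyclodecadienone A1.
- In its favour: no high dilution, a cheap terpene-derived six-membered ring, a concerted and well-understood reaction type, and a Z C4=C5 alkene guaranteed by the ring it comes from. On reliability of ring formation and on step count up to the carbocycle it is the better plan.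
- Against it here: A1 holds one of six stereocentres (C8) and none of the lactone carbons. C1/C10 would come from hydroboration of a ring alkene, C4/C5 from epoxidation of an enone, C6 from ketone reduction, all steered only by the conformation of a flexible ring. C11–C13 must still be attached at C7 and turned into a tetrasubstituted alkene. The enolate formed in the key step has the C8 ether in the β-position, so elimination is a built-in side path, and absolute configuration rests on chirality transfer through one transition-state geometry.
- Comparison: the chosen plan sets five stereocentres on an open chain and brings C11–C13 in with the alkyne, but pays with a harder ring closure. On mechanism the pericyclic step is more predictable than metathesis, which has a mode and an oligomerisation problem. On overall step economy the chosen plan is expected to be shorter because so little remains to be done after its ring closure.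

Alternative 2: The cut is the sp3–sp2 bond C3–C4. In the forward step 9-BBN hydroborates a terminal C2=C3 alkene and Pd(dppf)Cl2 with Cs2CO3 couples the C3 alkylborane with a (Z)-vinyl iodide at C4, giving the Z-cyclodecenone A2.
- In its favour: the Z geometry is fixed before ring closure (equal to the chosen plan, where the terpene fixes it), and C1, C6, C8 and C10 are all set on the open chain. On control of C8 this alternative is the better plan, since C8 is secure before cyclisation. The bond formed is a single bond between unhindered carbons.
- Against it here: C6 and C8 flank the C7 ketone and are epimerisable. Aqueous carbonate with an α-acyloxy ketone and an acetate invites hydrolysis and acyl shift, and the borane must spare the ketone. Ten-membered closure by this coupling has less support than larger rings, with protodeboronation and β-hydride elimination competing. After A2 the C11–C13 unit must be added to a ketone flanked by two oxygenated stereocentres and dehydrated to the tetrasubstituted alkene, and the C4=C5 alkene must be epoxidised on the correct face of the ring.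
- Comparison: both closures are metal-catalysed and need high dilution, so they are equal on that point. The chosen plan has the lactone carbons and the epoxide in place at cyclisation but leaves C8 to a facial choice. Five steps follow its ring closure against an estimated six or more, including a difficult olefination, after A2.

Alternative 3: The cut is C6–C7, made by contraction of a thirteen-membered cyclic ether (C6–O–CH2–C11=C7). In the forward step n-BuLi exchanges a stannyl group on C6 for lithium; the α-alkoxy allyl anion attacks C7 in a [2,3] shift while the O–CH2 bond breaks. The carbon released from oxygen becomes the exocyclic methylene on C11, and the product is cyclodecenol A3.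
- In its favour: a thirteen-membered ether is easier to close than a ten-membered carbocycle, the shift forms the C–C bond and two adjacent stereocentres through an ordered five-membered transition state, and C8 is set beforehand. On ease of ring closure and on C8 it is the equal or the better of the chosen plan.
- Against it here: the organolithium step excludes esters, so C1 and C8 travel as ethers and four protecting-group steps follow. The allyl anion is delocalised, so a [1,2] shift and attack through C4 compete. A3 has C7 as an sp3 carbon and a C11 methylene, so the alkene must be moved into C7=C11 with oxygenation of the methylene carbon; the C4=C5 alkene must be epoxidised and the lactone built.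
- Comparison: the sigmatropic contraction is stereochemically more predictable than the metathesis. The chosen plan reaches the cyclic stage with the acetate, the epoxide and all lactone carbons in the final pattern and needs five further steps against an estimated eight or more. It is the better on step and functional-group economy and the weaker on certainty of the ring-forming step.

Key step: step 11

Remark: 4, the tert-butyldimethylsilyl ether of prop-2-yn-1-ol, is taken as a purchased material.
Remark: 17 and 18 carry the configuration of 26 at C1, C4, C5, C6 and C10 without correction. The design changes are triethylsilyl on O6 (so the last deprotection is short) and building the C6 end before the C1 end (no protection and release of O6).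

Step 1
Reactants: 1 nerol [(2Z)-3,7-dimethylocta-2,6-dien-1-ol]
Product: 2 (2S,3R)-2,3-epoxynerol {[(2S,3R)-3-methyl-3-(4-methylpent-3-en-1-yl)oxiran-2-yl]methanol}
Conditions: Ti(OiPr)4 (cat.), L-(+)-diethyl tartrate (cat.), t-BuOOH, 4 Å molecular sieves, CH2Cl2, −20 °C
Reagents that add atoms: tert-butyl hydroperoxide, CC(C)(C)OO
Why: Sharpless asymmetric epoxidation touches only the allylic alkene; the L-(+)-tartrate complex delivers oxygen to the face that gives 4R,5S, and the Z alkene becomes the cis epoxide.

Step 2
Reactants: 2 (2S,3R)-2,3-epoxynerol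
Product: 3 (2R,3R)-2,3-epoxyneral [(2R,3R)-3-methyl-3-(4-methylpent-3-en-1-yl)oxirane-2-carbaldehyde]
Conditions: Dess–Martin periodinane, pyridine, CH2Cl2, 0 °C to rt; used crude
Reagents that add atoms: none
Why: Buffered Dess–Martin oxidation of a 2,3-epoxy alcohol should give the epoxy aldehyde without epoxide opening or loss of the C5 configuration (the descriptor at C5 changes only because the priorities change).

Step 3
Reactants: 3 (2R,3R)-2,3-epoxyneral; 4 tert-butyldimethyl(prop-2-yn-1-yloxy)silane
Product: 6 (1S)-4-(tert-butyldimethylsilyloxy)-1-[(2S,3R)-3-methyl-3-(4-methylpent-3-en-1-yl)oxiran-2-yl]but-2-yn-1-ol (4R,5S,6S), via lithium acetylide 5 (not isolated)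
Conditions: 4, n-BuLi, THF, −78 °C; then 3, −78 °C; NH4Cl quench
Reagents that add atoms: none
Why: Acetylide addition to an α,β-epoxy aldehyde should follow the Felkin–Anh sense, with attack anti to the C5–O bond, C4 gauche to the carbonyl oxygen and the nucleophile passing the C5 hydrogen, which gives 6S. The ring substituent cis to the formyl group on the epoxide blocks the competing rotamer.

Step 4
Reactants: 6 the (4R,5S,6S)-propargylic alcohol
Product: 7 triethylsilyl ether of 6 at O6 {tert-butyldimethyl[(4S)-4-[(2S,3R)-3-methyl-3-(4-methylpent-3-en-1-yl)oxiran-2-yl]-4-(triethylsilyloxy)but-2-yn-1-yl]oxysilane}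
Conditions: Et3SiCl, imidazole, DMAP (cat.), CH2Cl2, 0 °C to rt
Reagents that add atoms: chlorotriethylsilane, CC[Si](Cl)(CC)CC
Why: Silylation with the chloride and imidazole is chosen because a silyl triflate could trigger rearrangement of the adjacent epoxide.

Step 5
Reactants: 7 the bis-silyl ether
Product: 9 3-[(2R,3S)-3-[(1S)-4-(tert-butyldimethylsilyloxy)-1-(triethylsilyloxy)but-2-yn-1-yl]-2-methyloxiran-2-yl]propanal, via ozonide 8 (not isolated)
Conditions: O3, CH2Cl2, −78 °C, stopped at consumption of 7; then PPh3, −78 °C to rt
Reagents that add atoms: ozone, [O-][O+]=O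
Why: Ozonolysis with reductive work-up; the electron-rich trisubstituted alkene should react far faster than the internal alkyne, which is flanked by two silyloxy-bearing carbons, and the epoxy aldehyde is released under neutral, anhydrous conditions.

Step 6
Reactants: 10 (S)-but-3-yn-2-ol
Product: 11 (S)-but-3-yn-2-yl methanesulfonate
Conditions: MsCl, Et3N, CH2Cl2, −78 to 0 °C
Reagents that add atoms: methanesulfonyl chloride, CS(=O)(=O)Cl
Why: Sulfonylation at oxygen leaves the stereocentre untouched.

Step 7
Reactants: 9 the epoxy aldehyde; 11 (S)-but-3-yn-2-yl methanesulfonate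
Product: 13 (3R,4S)-6-[(2R,3S)-3-[(1S)-4-(tert-butyldimethylsilyloxy)-1-(triethylsilyloxy)but-2-yn-1-yl]-2-methyloxiran-2-yl]-3-methylhex-1-yn-4-ol (1S,10R), via allenylzinc mesylate 12 (not isolated)
Conditions: Pd(OAc)2 (5 mol%), PPh3 (5 mol%), Et2Zn, THF, −78 to −20 °C; pH 7 buffer quench at −20 °C; crude product taken on at once
Reagents that add atoms: none
Why: Marshall propargylation: zerovalent palladium ionises 11 in an anti SN2′ sense, transmetalation gives the (M)-allenylzinc 12, and this adds through a cyclic SE2′ transition state. The result is net inversion at the former carbinol carbon (10R) and the anti relation (1S), under reagent control because C2 is unbranched. The cold neutral quench keeps the C1 hydroxyl from opening the epoxide.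

Step 8
Reactants: 13 the homopropargylic alcohol
Product: 14 (3R,4S)-6-[(2R,3S)-3-[(1S)-4-(tert-butyldimethylsilyloxy)-1-(triethylsilyloxy)but-2-yn-1-yl]-2-methyloxiran-2-yl]-3-methylhex-1-yn-4-yl acetate
Conditions: Ac2O, pyridine, DMAP (cat.), CH2Cl2, 0 °C
Reagents that add atoms: acetic anhydride, CC(=O)OC(C)=O
Why: DMAP-catalysed acetylation installs the final C1 ester and removes the hydroxyl that could cyclise onto C4 of the epoxide.

Step 9
Reactants: 14 the diyne acetate
Product: 16 (3R,4S)-6-[(2R,3S)-3-[(1S)-4-(tert-butyldimethylsilyloxy)-1-(triethylsilyloxy)but-2-yn-1-yl]-2-methyloxiran-2-yl]-3-methyl-1-oxohexan-4-yl acetate, via alkenylborane 15 (not isolated)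
Conditions: Cy2BH (from BH3·SMe2 and cyclohexene), THF, 0 °C; then NaBO3·4H2O, THF/H2O, rt
Reagents that add atoms: sodium perborate, O=BO[O-].[Na+]
Why: Anti-Markovnikov monohydroboration of a terminal alkyne with a dialkylborane and mild perborate oxidation give the aldehyde. The terminal alkyne should react much faster than the hindered internal one, and perborate spares the acetate.

Step 10
Reactants: 16 the C8 aldehyde
Product: 17 (4R,5S)-7-[(2R,3S)-3-[(1S)-4-(tert-butyldimethylsilyloxy)-1-(triethylsilyloxy)but-2-yn-1-yl]-2-methyloxiran-2-yl]-4-methylhept-1-en-5-yl acetate (1S,4R,5S,6S,10R)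
Conditions: Ph3PCH3Br, KN(SiMe3)2, THF, 0 °C; then 16, −78 to 0 °C
Reagents that add atoms: methyltriphenylphosphonium bromide, C[P+](c1ccccc1)(c1ccccc1)c1ccccc1.[Br-]
Why: Wittig methylenation; the aldehyde reacts far faster than the acetate with a small excess of ylide at low temperature, and no stereocentre is α to the carbonyl.

Step 11
Reactants: 17 the epoxy enyne
Product: 18 (1S,4R,5S,6S,7Z,10R)-1-acetoxy-12-(tert-butyldimethylsilyloxy)-4,5-epoxy-6-(triethylsilyloxy)germacra-7,11(13)-diene
Conditions: (H2IMes)(PCy3)Cl2Ru=CHPh (second-generation Grubbs catalyst, 15 mol% in portions), toluene, 0.002 M, 80 °C, argon, no ethylene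
Reagents that add atoms: none
Why: The catalyst should load on the monosubstituted C8 alkene to give a ruthenium alkylidene at C8 (ene-first path), because the internal alkyne between two silyloxy-bearing carbons is too hindered for intermolecular attack. Intramolecular [2+2] addition to C7≡C11 joins C8 to C7, and opening of the ruthenacyclobutene leaves a vinylcarbene at C11. That carbene takes the methylene carbon C13 from the alkene of a second molecule of 17, forming C11=C13 and regenerating the C8 alkylidene, so no atom is lost. The closest known reaction type is ring-closing enyne metathesis of 1,n-enynes to 1-(alk-1-en-2-yl)cycloalkenes, documented for small and medium rings with ten at the upper edge. The ring closes in the exo mode with respect to the alkyne (ten-membered, containing C7 but not C11), as opposed to endo closure to an eleven-membered ring. No stereocentre is formed; the new stereo element is the Z geometry of C7=C8 (C6 and C9 cis), which the ring and the metallacycle geometry are expected to impose. The step needs cyclisation over alkene dimerisation and exo over endo closure; high dilution, the absence of ethylene and the turns set by the cis epoxide and the branched C6 and C10 carbons are the elements that should secure this.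

Step 12
Reactants: 18 the cyclic diene
Product: 20 (1S,4R,5S,6S,8S,10R)-1-acetoxy-12-(tert-butyldimethylsilyloxy)-4,5-epoxy-6-(triethylsilyloxy)germacr-7(11)-ene-8,13-diol (C13 cis to C8), via endoperoxide 19 (not isolated)
Conditions: O2, visible light, tetraphenylporphyrin (cat.), CH2Cl2, −20 °C; then thiourea, MeOH, rt
Reagents that add atoms: dioxygen, O=O
Why: Singlet oxygen adds suprafacially across C8 and C13 of the s-cis diene, so both new oxygens end cis on C7=C11 and C12 ends cis to C6; thiourea then cleaves the O–O bond without touching the epoxide or esters. The 8S face is expected because the electrophile should approach anti to the ring carbon C5 with the C6–O bond near the diene plane (inside-alkoxy arrangement). O6 is kept silylated so that no hydrogen bond steers oxygen to the other face.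

Step 13
Reactants: 20 the 8,13-diol
Product: 21 13-acetate of 20 [(1S,4R,5S,6S,8S,10R)-1,13-diacetoxy-12-(tert-butyldimethylsilyloxy)-4,5-epoxy-6-(triethylsilyloxy)germacr-7(11)-en-8-ol]
Conditions: AcCl (1.1 equiv), 2,4,6-collidine, CH2Cl2, −78 °C
Reagents that add atoms: acetyl chloride, CC(Cl)=O
Why: Acetyl chloride with a hindered pyridine base at low temperature acylates a primary hydroxyl in preference to a secondary one, here the secondary one being in the ring next to a tetrasubstituted alkene.

Step 14
Reactants: 21 the 13-acetate
Product: 22 8-tiglate of 21 [(1S,4R,5S,6S,8S,10R)-1,13-diacetoxy-12-(tert-butyldimethylsilyloxy)-4,5-epoxy-8-tigloyloxy-6-(triethylsilyloxy)germacr-7(11)-ene]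
Conditions: tigloyl chloride, pyridine, DMAP (cat.), CH2Cl2, 0 °C to rt
Reagents that add atoms: tigloyl chloride [(E)-2-methylbut-2-enoyl chloride], C/C=C(\C)C(Cl)=O
Why: DMAP-catalysed acylation of the secondary allylic hydroxyl; pyridine in place of a trialkylamine avoids vinylketene formation and deconjugation of the unsaturated acyl group.

Step 15
Reactants: 22 the fully acylated bis-silyl ether
Product: 23 (1S,4R,5S,6S,8S,10R)-1,13-diacetoxy-4,5-epoxy-8-tigloyloxygermacr-7(11)-ene-6,12-diol (C12 cis to C6)
Conditions: HF·pyridine, excess pyridine, THF, 0 °C to rt; NaHCO3 quench; used directly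
Reagents that add atoms: none
Why: Buffered HF·pyridine cleaves the secondary triethylsilyl and the primary tert-butyldimethylsilyl ether under weakly acidic conditions in which ester groups should not migrate, and a trisubstituted epoxide normally survives short exposure.

Step 16
Reactants: 23 the 6,12-diol
Product: 26 (1S,4R,5S,6S,8S,10R)-1,13-diacetoxy-4,5-epoxy-8-tigloyloxygermacr-7(11)-en-12,6-olide, via hydroxy enal 24 (not isolated), via lactol 25 (not isolated)
Conditions: TEMPO (20 mol%), PhI(OAc)2 (2.5 equiv), CH2Cl2, rt
Reagents that add atoms: none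
Why: Oxoammonium oxidation takes the primary allylic hydroxyl first; the enal is trapped by the cis C6 hydroxyl as a five-membered lactol, which is oxidised on to the butenolide (oxidative lactonisation of a 1,4-diol).

Compound list

1 | nerol, (2Z)-3,7-dimethylocta-2,6-dien-1-ol | CC(C)=CCC/C(C)=C\CO | starting material
2 | (2S,3R)-2,3-epoxynerol | CC(C)=CCC[C@@]1(C)O[C@H]1CO | intermediate
3 | (2R,3R)-2,3-epoxyneral | CC(C)=CCC[C@@]1(C)O[C@H]1C=O | intermediate
4 | tert-butyldimethyl(prop-2-yn-1-yloxy)silane | C#CCO[Si](C)(C)C(C)(C)C | starting material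
5 | lithium 3-(tert-butyldimethylsilyloxy)prop-1-yn-1-ide | [Li]C#CCO[Si](C)(C)C(C)(C)C | intermediate
6 | (1S)-4-(tert-butyldimethylsilyloxy)-1-[(2S,3R)-3-methyl-3-(4-methylpent-3-en-1-yl)oxiran-2-yl]but-2-yn-1-ol | CC(C)=CCC[C@@]1(C)O[C@H]1[C@@H](O)C#CCO[Si](C)(C)C(C)(C)C | intermediate
7 | triethylsilyl ether of 6 at O6 | CC(C)=CCC[C@@]1(C)O[C@H]1[C@@H](O[Si](CC)(CC)CC)C#CCO[Si](C)(C)C(C)(C)C | intermediate
8 | secondary ozonide (1,2,4-trioxolane) of 7 at the prenyl alkene, mixture at the new ring carbon | CC1(C)OOC(CC[C@@]2(C)O[C@H]2[C@@H](O[Si](CC)(CC)CC)C#CCO[Si](C)(C)C(C)(C)C)O1 | intermediate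
9 | 3-[(2R,3S)-3-[(1S)-4-(tert-butyldimethylsilyloxy)-1-(triethylsilyloxy)but-2-yn-1-yl]-2-methyloxiran-2-yl]propanal | O=CCC[C@@]1(C)O[C@H]1[C@@H](O[Si](CC)(CC)CC)C#CCO[Si](C)(C)C(C)(C)C | intermediate
10 | (S)-but-3-yn-2-ol | C#C[C@H](C)O | starting material
11 | (S)-but-3-yn-2-yl methanesulfonate | C#C[C@H](C)OS(C)(=O)=O | intermediate
12 | (M)-buta-1,2-dien-1-ylzinc methanesulfonate | [H]C(C)=[C@@]=C([H])[Zn]OS(C)(=O)=O | intermediate
13 | (3R,4S)-6-[(2R,3S)-3-[(1S)-4-(tert-butyldimethylsilyloxy)-1-(triethylsilyloxy)but-2-yn-1-yl]-2-methyloxiran-2-yl]-3-methylhex-1-yn-4-ol | C#C[C@@H](C)[C@@H](O)CC[C@@]1(C)O[C@H]1[C@@H](O[Si](CC)(CC)CC)C#CCO[Si](C)(C)C(C)(C)C | intermediate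
14 | acetate of 13 at O1 | C#C[C@@H](C)[C@@H](OC(C)=O)CC[C@@]1(C)O[C@H]1[C@@H](O[Si](CC)(CC)CC)C#CCO[Si](C)(C)C(C)(C)C | intermediate
15 | (E)-alkenyl(dicyclohexyl)borane from 14, boron on C8 | C1CCCCC1B(C1CCCCC1)/C=C/[C@@H](C)[C@@H](OC(C)=O)CC[C@@]1(C)O[C@H]1[C@@H](O[Si](CC)(CC)CC)C#CCO[Si](C)(C)C(C)(C)C | intermediate
16 | (3R,4S)-6-[(2R,3S)-3-[(1S)-4-(tert-butyldimethylsilyloxy)-1-(triethylsilyloxy)but-2-yn-1-yl]-2-methyloxiran-2-yl]-3-methyl-1-oxohexan-4-yl acetate | O=CC[C@@H](C)[C@@H](OC(C)=O)CC[C@@]1(C)O[C@H]1[C@@H](O[Si](CC)(CC)CC)C#CCO[Si](C)(C)C(C)(C)C | intermediate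
17 | (4R,5S)-7-[(2R,3S)-3-[(1S)-4-(tert-butyldimethylsilyloxy)-1-(triethylsilyloxy)but-2-yn-1-yl]-2-methyloxiran-2-yl]-4-methylhept-1-en-5-yl acetate | C=CC[C@@H](C)[C@@H](OC(C)=O)CC[C@@]1(C)O[C@H]1[C@@H](O[Si](CC)(CC)CC)C#CCO[Si](C)(C)C(C)(C)C | intermediate
18 | (1S,4R,5S,6S,7Z,10R)-1-acetoxy-12-(tert-butyldimethylsilyloxy)-4,5-epoxy-6-(triethylsilyloxy)germacra-7,11(13)-diene | C=C(CO[Si](C)(C)C(C)(C)C)/C1=C/C[C@@H](C)[C@@H](OC(C)=O)CC[C@@]2(C)O[C@H]2[C@H]1O[Si](CC)(CC)CC | intermediate
19 | (1S,4R,5S,6S,8S,10R)-1-acetoxy-12-(tert-butyldimethylsilyloxy)-4,5-epoxy-8,13-epidioxy-6-(triethylsilyloxy)germacr-7(11)-ene | O1OCC(CO[Si](C)(C)C(C)(C)C)=C2[C@@H]1C[C@@H](C)[C@@H](OC(C)=O)CC[C@@]3(C)O[C@H]3[C@H]2O[Si](CC)(CC)CC | intermediate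
20 | (1S,4R,5S,6S,8S,10R)-1-acetoxy-12-(tert-butyldimethylsilyloxy)-4,5-epoxy-6-(triethylsilyloxy)germacr-7(11)-ene-8,13-diol | OC/C(CO[Si](C)(C)C(C)(C)C)=C1\[C@@H](O)C[C@@H](C)[C@@H](OC(C)=O)CC[C@@]2(C)O[C@H]2[C@H]1O[Si](CC)(CC)CC | intermediate
21 | 13-acetate of 20 | CC(=O)OC/C(CO[Si](C)(C)C(C)(C)C)=C1\[C@@H](O)C[C@@H](C)[C@@H](OC(C)=O)CC[C@@]2(C)O[C@H]2[C@H]1O[Si](CC)(CC)CC | intermediate
22 | 8-tiglate of 21 | C/C=C(\C)C(=O)O[C@H]1C[C@@H](C)[C@@H](OC(C)=O)CC[C@@]2(C)O[C@H]2[C@@H](O[Si](CC)(CC)CC)/C1=C(/COC(C)=O)CO[Si](C)(C)C(C)(C)C | intermediate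
23 | (1S,4R,5S,6S,8S,10R)-1,13-diacetoxy-4,5-epoxy-8-tigloyloxygermacr-7(11)-ene-6,12-diol | C/C=C(\C)C(=O)O[C@H]1C[C@@H](C)[C@@H](OC(C)=O)CC[C@@]2(C)O[C@H]2[C@@H](O)/C1=C(/COC(C)=O)CO | intermediate
24 | 12-aldehyde of 23 (6-hydroxy enal) | C/C=C(\C)C(=O)O[C@H]1C[C@@H](C)[C@@H](OC(C)=O)CC[C@@]2(C)O[C@H]2[C@@H](O)/C1=C(/COC(C)=O)C=O | intermediate
25 | lactol of 24 (12-hydroxy-6,12-epoxide, both C12 epimers) | C/C=C(\C)C(=O)O[C@H]1C[C@@H](C)[C@@H](OC(C)=O)CC[C@@]2(C)O[C@H]2[C@H]2OC(O)C(COC(C)=O)=C12 | intermediate
26 | (1S,4R,5S,6S,8S,10R)-1,13-diacetoxy-4,5-epoxy-8-tigloyloxygermacr-7(11)-en-12,6-olide (CNP0287840.1) | C/C=C(\C)C(=O)O[C@H]1C[C@@H](C)[C@@H](OC(C)=O)CC[C@@]2(C)O[C@H]2[C@H]2OC(=O)C(COC(C)=O)=C12 | target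

Total step count: 16. Longest linear sequence: 15 steps (steps 1–5 and 7–16, from 1); step 6 is a one-step branch that joins at step 7.

Least certain steps

Step 11 (key step). Ring closure may lose to intermolecular alkene metathesis, or may run in the endo mode to the eleven-membered ring, because ten-membered exo closure lies at the edge of what the ene-first pathway tolerates; leakage to the E ring alkene is a further possibility. The fallback sets out from 17 and returns at 18. The triethylsilyl group is removed selectively (PPTS, MeOH, 0 °C) to give the enyne alcohol F1. Cross-metathesis of its alkyne with ethylene (1 atm, second-generation Grubbs catalyst, CH2Cl2, 40 °C) gives the 2,3-disubstituted butadiene, triene F2. Ring-closing olefin metathesis of F2 at high dilution under argon should then close C7=C8 with loss of ethylene to the cyclic dienol F3; the free allylic hydroxyl on C6 is expected to favour reaction at the C7 methylene over the C11 methylene. Silylation (Et3SiCl, imidazole) returns 18.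

Step 12. Facial discrimination at C8 may be poor, because the two faces of the diene differ only through the conformation around C6 and the ring; ene-type hydroperoxidation of C7=C8 may also compete with the [4+2] addition. The fallback sets out from 18 and returns at 22. If oxygen adds mainly to the other face, the same operation gives the 8-epi endoperoxide F4 and, after thiourea, the 8-epi diol F5. Acetylation as in step 13 gives the 8-epi monoacetate F6. Mitsunobu esterification with tiglic acid (PPh3, DIAD, toluene, 0 °C) then installs the tiglate with inversion at C8 and arrives at 22.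

Step 15. During the time needed for the primary tert-butyldimethylsilyl ether, fluoride may open the epoxide under acid assistance, or an acyl group may shift from O13 to the freed O12 or from O8 to O6. The fallback sets out from 20 and returns at 26. The ene-diol of 20 is tied up as the seven-membered acetonide F7 (2,2-dimethoxypropane, PPTS, CH2Cl2). With no ester near the silyl ethers, Bu4NF (THF, 0 °C) removes both to give the diol F8. TEMPO and PhI(OAc)2 oxidise it through the hydroxy enal F9 and the lactol F10 to the butenolide acetonide F11. PPTS in MeOH releases the diol lactone F12; acetyl chloride and collidine at −78 °C give the 13-acetate F13, and tigloyl chloride, pyridine and DMAP give 26.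

Step 3. Facial discrimination in the addition to the epoxy aldehyde may be insufficient, since the Felkin–Anh preference of lithium acetylides is only moderate. The fallback sets out from 6, taken as its mixture with the C6 epimer F14, and returns at 6. Dess–Martin oxidation of the mixture gives the epoxy ynone F15. Transfer hydrogenation with RuCl[(R,R)-TsDPEN](p-cymene) in i-PrOH, in which the alkyne takes the site usually held by an aryl group, should reduce it to 6 under catalyst control.

Step 9. Chemoselectivity may be lost through hydroboration of the internal alkyne or double hydroboration of the terminal one, and the acetate may be partly cleaved during oxidation. The fallback sets out from 14 and returns at 16. Anti-Markovnikov hydration with CpRu(MeCN)3PF6 and 5,5′-bis(trifluoromethyl)-2,2′-bipyridine in aqueous N-methylpyrrolidone at rt proceeds through a ruthenium vinylidene, which only a terminal alkyne can form, and gives 16 directly without a new intermediate.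

Further compounds

F1 | step 11 | (4R,5S)-7-[(2R,3S)-3-[(1S)-4-(tert-butyldimethylsilyloxy)-1-hydroxybut-2-yn-1-yl]-2-methyloxiran-2-yl]-4-methylhept-1-en-5-yl acetate | C=CC[C@@H](C)[C@@H](OC(C)=O)CC[C@@]1(C)O[C@H]1[C@@H](O)C#CCO[Si](C)(C)C(C)(C)C
F2 | step 11 | triene from F1 and ethylene (C7 and C11 each carrying a methylene) | C=CC[C@@H](C)[C@@H](OC(C)=O)CC[C@@]1(C)O[C@H]1[C@@H](O)C(=C)C(=C)CO[Si](C)(C)C(C)(C)C
F3 | step 11 | (1S,4R,5S,6S,7Z,10R)-1-acetoxy-12-(tert-butyldimethylsilyloxy)-4,5-epoxygermacra-7,11(13)-dien-6-ol | C=C(CO[Si](C)(C)C(C)(C)C)/C1=C/C[C@@H](C)[C@@H](OC(C)=O)CC[C@@]2(C)O[C@H]2[C@H]1O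
F4 | step 12 | 8R epimer of endoperoxide 19 | O1OCC(CO[Si](C)(C)C(C)(C)C)=C2[C@H]1C[C@@H](C)[C@@H](OC(C)=O)CC[C@@]3(C)O[C@H]3[C@H]2O[Si](CC)(CC)CC
F5 | step 12 | 8R epimer of diol 20 | OC/C(CO[Si](C)(C)C(C)(C)C)=C1\[C@H](O)C[C@@H](C)[C@@H](OC(C)=O)CC[C@@]2(C)O[C@H]2[C@H]1O[Si](CC)(CC)CC
F6 | step 12 | 8R epimer of monoacetate 21 | CC(=O)OC/C(CO[Si](C)(C)C(C)(C)C)=C1\[C@H](O)C[C@@H](C)[C@@H](OC(C)=O)CC[C@@]2(C)O[C@H]2[C@H]1O[Si](CC)(CC)CC
F7 | step 15 | 8,13-O-isopropylidene acetal of 20 | CC1(C)OCC(CO[Si](C)(C)C(C)(C)C)=C2[C@@H](O1)C[C@@H](C)[C@@H](OC(C)=O)CC[C@@]3(C)O[C@H]3[C@H]2O[Si](CC)(CC)CC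
F8 | step 15 | 6,12-diol from F7 (both silyl groups removed) | CC1(C)OCC(CO)=C2[C@@H](O1)C[C@@H](C)[C@@H](OC(C)=O)CC[C@@]3(C)O[C@H]3[C@H]2O
F9 | step 15 | 12-aldehyde of F8 | CC1(C)OCC(C=O)=C2[C@@H](O1)C[C@@H](C)[C@@H](OC(C)=O)CC[C@@]3(C)O[C@H]3[C@H]2O
F10 | step 15 | lactol from F9 (12-hydroxy-6,12-epoxide, both C12 epimers) | CC1(C)OCC2=C3[C@@H](O1)C[C@@H](C)[C@@H](OC(C)=O)CC[C@@]4(C)O[C@H]4[C@H]3OC2O
F11 | step 15 | 12,6-olide 8,13-acetonide | CC1(C)OCC2=C3[C@@H](O1)C[C@@H](C)[C@@H](OC(C)=O)CC[C@@]4(C)O[C@H]4[C@H]3OC2=O
F12 | step 15 | (1S,4R,5S,6S,8S,10R)-1-acetoxy-4,5-epoxy-8,13-dihydroxygermacr-7(11)-en-12,6-olide | OCC1=C2[C@@H](O)C[C@@H](C)[C@@H](OC(C)=O)CC[C@@]3(C)O[C@H]3[C@H]2OC1=O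
F13 | step 15 | 13-acetate of F12 | CC(=O)OCC1=C2[C@@H](O)C[C@@H](C)[C@@H](OC(C)=O)CC[C@@]3(C)O[C@H]3[C@H]2OC1=O
F14 | step 3 | C6 epimer of 6, (1R)-carbinol | CC(C)=CCC[C@@]1(C)O[C@H]1[C@H](O)C#CCO[Si](C)(C)C(C)(C)C
F15 | step 3 | 4-(tert-butyldimethylsilyloxy)-1-[(2R,3R)-3-methyl-3-(4-methylpent-3-en-1-yl)oxiran-2-yl]but-2-yn-1-one | CC(C)=CCC[C@@]1(C)O[C@H]1C(=O)C#CCO[Si](C)(C)C(C)(C)C
F0 | step 9 | none | none
A1 | alternative 1 | (2Z,6E,9S)-9-[(4-methoxyphenyl)methoxy]-3,7-dimethylcyclodeca-2,6-dien-1-one | C1C(=O)/C=C(C)\CC/C=C(C)/C[C@@H]1OCc1ccc(OC)cc1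
A2 | alternative 2 | Z-cyclodecenone with C7 ketone, C1 acetate, C8 tiglate and C6 triethylsilyl ether | C/C=C(\C)C(=O)O[C@H]1C[C@@H](C)[C@@H](OC(C)=O)CC/C(C)=C\[C@@H](O[Si](CC)(CC)CC)C1=O
A3 | alternative 3 | cyclodec-4-en-6-ol with the 3-(tert-butyldimethylsilyloxy)prop-1-en-2-yl group on C7, 4-methoxybenzyl ether on C8 and tert-butyldimethylsilyl ether on C1 | C1C/C(C)=C\[C@@H](O)[C@H](C(=C)CO[Si](C)(C)C(C)(C)C)[C@@H](OCc2ccc(OC)cc2)C[C@@H](C)[C@H]1O[Si](C)(C)C(C)(C)C
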